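**Strategy.** The tetramer is built as its nonamethyl ether from ring A outwards. Each aryl ether bond is formed on a ring that carries a formyl group, which a Dakin oxidation later turns into a hydroxyl. Everything rests on disconnecting the D3–O and D5–O bonds of the pyrogallol ring D. D3 and D5 flank D4 and lie meta to the ether carbon D1, so ring D can enter as 2,6-dibromo-4-fluorobenzaldehyde (D4 being the formyl-bearing carbon), an SNAr electrophile for the hindered ring C phenol. In one operation, copper-catalysed exchange with methoxide converts both C–Br bonds of the four-ring dibromo acetal 14 into methyl ethers, giving 15.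

Key step: step 8

Remark on the chemistry: 2-bromo-4,6-dimethoxybenzaldehyde and 4-bromo-2,6-dimethoxybenzaldehyde are assumed to be purchasable, so ring B carries its formyl group at B2 before the first coupling and no regiochemically ambiguous formylation of a polymethoxy diaryl ether is needed; the target has no stereocentre; ring atoms are numbered from the ether carbons (B1 bears the oxygen to ring A, B2 and C1 the oxygen between rings B and C, C4 and D1 the oxygen between rings C and D).

**Step 1**
Reactants: 1 2,4,6-trimethoxybenzaldehyde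
Product: 3 2,4,6-trimethoxyphenol, via 2,4,6-trimethoxyphenyl formate 2 (not isolated)
Conditions: mCPBA, CH2Cl2, 0 °C to rt; NaHCO3 wash; then K2CO3 (cat.), MeOH, rt, argon
Reagents that add atoms: mCPBA, O=C(OO)c1cccc(Cl)c1
Why: Dakin oxidation in its Baeyer–Villiger form, in which the electron-rich aryl group migrates in the Criegee adduct to give the aryl formate, which base-catalysed methanolysis cleaves to the phenol.

**Step 2**
Reactants: 3 2,4,6-trimethoxyphenol; 4 2-bromo-4,6-dimethoxybenzaldehyde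
Product: 5 2,4-dimethoxy-6-(2,4,6-trimethoxyphenoxy)benzaldehyde
Conditions: CuI (10 mol%), picolinic acid (20 mol%), K3PO4, DMSO, 90 °C, argon
Reagents that add atoms: none
Why: Ullmann diaryl ether coupling, in which the ortho-formyl group activates the C–Br bond of 4 and the picolinate ligand suits the 2,6-disubstituted phenoxide, while the formyl carbon already marks B2 as the site of the next oxygen.

**Step 3**
Reactants: 5 2,4-dimethoxy-6-(2,4,6-trimethoxyphenoxy)benzaldehyde
Product: 7 2,4-dimethoxy-6-(2,4,6-trimethoxyphenoxy)phenol, via ring B aryl formate 6 (not isolated)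
Conditions: mCPBA, CH2Cl2, 0 °C to rt; NaHCO3 wash; then K2CO3 (cat.), MeOH, rt, argon
Reagents that add atoms: mCPBA, O=C(OO)c1cccc(Cl)c1
Why: Dakin oxidation, favoured because the aldehyde sits ortho and para to three oxygen donors so that aryl migration outruns hydride migration, and the diaryl ether and methyl ethers are inert to peracid at this temperature.

**Step 4**
Reactants: 7 2,4-dimethoxy-6-(2,4,6-trimethoxyphenoxy)phenol; 8 4-bromo-2,6-dimethoxybenzaldehyde
Product: 9 4-[2,4-dimethoxy-6-(2,4,6-trimethoxyphenoxy)phenoxy]-2,6-dimethoxybenzaldehyde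
Conditions: CuI (10 mol%), picolinic acid (20 mol%), K3PO4, DMSO, 100 °C, argon
Reagents that add atoms: none
Why: Ullmann diaryl ether coupling of a hindered phenoxide with a bromide that is unhindered at the C–Br carbon and made electron-poor by its para-formyl group, which at the same time marks C4 for the later hydroxyl.

**Step 5**
Reactants: 9 4-[2,4-dimethoxy-6-(2,4,6-trimethoxyphenoxy)phenoxy]-2,6-dimethoxybenzaldehyde
Product: 11 4-[2,4-dimethoxy-6-(2,4,6-trimethoxyphenoxy)phenoxy]-2,6-dimethoxyphenol, via ring C aryl formate 10 (not isolated)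
Conditions: mCPBA (1.1 equiv), CH2Cl2, 0 °C; NaHCO3 wash; then K2CO3 (cat.), MeOH, rt, argon
Reagents that add atoms: mCPBA, O=C(OO)c1cccc(Cl)c1
Why: Dakin oxidation of a 2,6-dimethoxy-4-aryloxybenzaldehyde, whose strongly donating ring migrates readily, with the oxidant kept near one equivalent so that the electron-rich phenol formed is not oxidised further.

**Step 6**
Reactants: 11 4-[2,4-dimethoxy-6-(2,4,6-trimethoxyphenoxy)phenoxy]-2,6-dimethoxyphenol; 12 2,6-dibromo-4-fluorobenzaldehyde
Product: 13 2,6-dibromo-4-{4-[2,4-dimethoxy-6-(2,4,6-trimethoxyphenoxy)phenoxy]-2,6-dimethoxyphenoxy}benzaldehyde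
Conditions: K2CO3, DMF, 80 °C, argon
Reagents that add atoms: none
Why: Nucleophilic aromatic substitution by addition–elimination at the C–F carbon para to the formyl group, where fluoride is displaced much faster than the ortho bromides, which are also shielded from the bulky phenoxide and stay untouched in the absence of copper.

**Step 7**
Reactants: 13 2,6-dibromo-4-{4-[2,4-dimethoxy-6-(2,4,6-trimethoxyphenoxy)phenoxy]-2,6-dimethoxyphenoxy}benzaldehyde
Product: 14 1,3-dibromo-2-(dimethoxymethyl)-5-{4-[2,4-dimethoxy-6-(2,4,6-trimethoxyphenoxy)phenoxy]-2,6-dimethoxyphenoxy}benzene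
Conditions: HC(OMe)3, TsOH·H2O (cat.), MeOH, 60 °C; Et3N quench
Reagents that add atoms: trimethyl orthoformate, COC(OC)OC; methanol, CO
Why: Acid-catalysed acetalisation driven to completion by the orthoformate as water scavenger, which removes the acceptor from ring D before methoxide is used.

**Step 8**
Reactants: 14 1,3-dibromo-2-(dimethoxymethyl)-5-{4-[2,4-dimethoxy-6-(2,4,6-trimethoxyphenoxy)phenoxy]-2,6-dimethoxyphenoxy}benzene
Product: 15 2-(dimethoxymethyl)-1,3-dimethoxy-5-{4-[2,4-dimethoxy-6-(2,4,6-trimethoxyphenoxy)phenoxy]-2,6-dimethoxyphenoxy}benzene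
Conditions: CuBr (0.3 equiv), NaOMe (5.4 M in MeOH, 10 equiv), DMF, 110 °C, argon; basic aqueous work-up
Reagents that add atoms: sodium methoxide, [Na+].[O-]C
Why: NaOMe and CuBr should form a monovalent copper methoxide CuOMe (Na[Cu(OMe)2] in excess methoxide) that adds oxidatively to each C–Br bond of ring D to give an aryl trivalent copper species, from which reductive elimination releases the aryl methyl ether and returns monovalent copper. The closest known reaction is the Ullmann-type exchange of aryl bromides with NaOMe under copper catalysis in MeOH–DMF, by which 5-bromovanillin is turned into syringaldehyde. No ring is closed and no stereocentre is formed; the two new bonds are D3–O and D5–O. The two bromides are related by symmetry and the neighbouring acetal oxygens can hold copper near the C–Br bonds, so the second exchange should still proceed although the first methoxy group makes the ring more electron-rich. The selectivity needed is exchange of bromide without cleavage of the three diaryl ether links and without replacement of bromine by hydrogen: copper engages only the C–Br bonds, the base-stable acetal removes the para acceptor that would let methoxide expel the ring C phenoxide by SNAr, and dry concentrated methoxide under argon limits reduction.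

**Step 9**
Reactants: 15 2-(dimethoxymethyl)-1,3-dimethoxy-5-{4-[2,4-dimethoxy-6-(2,4,6-trimethoxyphenoxy)phenoxy]-2,6-dimethoxyphenoxy}benzene
Product: 16 4-{4-[2,4-dimethoxy-6-(2,4,6-trimethoxyphenoxy)phenoxy]-2,6-dimethoxyphenoxy}-2,6-dimethoxybenzaldehyde
Conditions: 1 M HCl, THF, rt
Reagents that add atoms: water, O
Why: Acid-catalysed acetal hydrolysis, fast here because the oxocarbenium ion is stabilised by three oxygen donors on ring D, under conditions that leave aryl ethers intact.

**Step 10**
Reactants: 16 4-{4-[2,4-dimethoxy-6-(2,4,6-trimethoxyphenoxy)phenoxy]-2,6-dimethoxyphenoxy}-2,6-dimethoxybenzaldehyde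
Product: 18 4-{4-[2,4-dimethoxy-6-(2,4,6-trimethoxyphenoxy)phenoxy]-2,6-dimethoxyphenoxy}-2,6-dimethoxyphenol, via ring D aryl formate 17 (not isolated)
Conditions: mCPBA (1.1 equiv), CH2Cl2, 0 °C; NaHCO3 wash; then K2CO3 (cat.), MeOH, rt, argon
Reagents that add atoms: mCPBA, O=C(OO)c1cccc(Cl)c1
Why: Dakin oxidation of the same 2,6-dimethoxy-4-aryloxybenzaldehyde type as in step 5, which installs the D4 oxygen only after the whole skeleton is in place.

**Step 11**
Reactants: 18 4-{4-[2,4-dimethoxy-6-(2,4,6-trimethoxyphenoxy)phenoxy]-2,6-dimethoxyphenoxy}-2,6-dimethoxyphenol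
Product: 19 2-{2-[3,5-dihydroxy-4-(3,4,5-trihydroxyphenoxy)phenoxy]-3,5-dihydroxyphenoxy}benzene-1,3,5-triol (CNP0018314.0)
Conditions: BBr3 (20 equiv), CH2Cl2, −78 °C to rt; then ice-water, argon, degassed solvents
Reagents that add atoms: none
Why: Lewis acid-mediated cleavage of the nine aryl methyl ethers by bromide attack on the methyl group of each boron-complexed ether, whereas the diaryl ether links offer no sp3 carbon for attack and should survive.

**Compound list**

1 | 2,4,6-trimethoxybenzaldehyde | COc1cc(OC)c(C=O)c(OC)c1 | starting material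
2 | 2,4,6-trimethoxyphenyl formate | COc1cc(OC)c(OC=O)c(OC)c1 | intermediate
3 | 2,4,6-trimethoxyphenol | COc1cc(OC)c(O)c(OC)c1 | intermediate
4 | 2-bromo-4,6-dimethoxybenzaldehyde | COc1cc(Br)c(C=O)c(OC)c1 | starting material
5 | 2,4-dimethoxy-6-(2,4,6-trimethoxyphenoxy)benzaldehyde | COc1cc(OC)c(Oc2cc(OC)cc(OC)c2C=O)c(OC)c1 | intermediate
6 | 2,4-dimethoxy-6-(2,4,6-trimethoxyphenoxy)phenyl formate | COc1cc(OC)c(Oc2cc(OC)cc(OC)c2OC=O)c(OC)c1 | intermediate
7 | 2,4-dimethoxy-6-(2,4,6-trimethoxyphenoxy)phenol | COc1cc(OC)c(Oc2cc(OC)cc(OC)c2O)c(OC)c1 | intermediate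
8 | 4-bromo-2,6-dimethoxybenzaldehyde | COc1cc(Br)cc(OC)c1C=O | starting material
9 | 4-[2,4-dimethoxy-6-(2,4,6-trimethoxyphenoxy)phenoxy]-2,6-dimethoxybenzaldehyde | COc1cc(OC)c(Oc2cc(OC)cc(OC)c2Oc2cc(OC)c(C=O)c(OC)c2)c(OC)c1 | intermediate
10 | 4-[2,4-dimethoxy-6-(2,4,6-trimethoxyphenoxy)phenoxy]-2,6-dimethoxyphenyl formate | COc1cc(OC)c(Oc2cc(OC)cc(OC)c2Oc2cc(OC)c(OC=O)c(OC)c2)c(OC)c1 | intermediate
11 | 4-[2,4-dimethoxy-6-(2,4,6-trimethoxyphenoxy)phenoxy]-2,6-dimethoxyphenol | COc1cc(OC)c(Oc2cc(OC)cc(OC)c2Oc2cc(OC)c(O)c(OC)c2)c(OC)c1 | intermediate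
12 | 2,6-dibromo-4-fluorobenzaldehyde | O=Cc1c(Br)cc(F)cc1Br | starting material
13 | 2,6-dibromo-4-{4-[2,4-dimethoxy-6-(2,4,6-trimethoxyphenoxy)phenoxy]-2,6-dimethoxyphenoxy}benzaldehyde | COc1cc(OC)c(Oc2cc(OC)cc(OC)c2Oc2cc(OC)c(Oc3cc(Br)c(C=O)c(Br)c3)c(OC)c2)c(OC)c1 | intermediate
14 | 1,3-dibromo-2-(dimethoxymethyl)-5-{4-[2,4-dimethoxy-6-(2,4,6-trimethoxyphenoxy)phenoxy]-2,6-dimethoxyphenoxy}benzene | COc1cc(OC)c(Oc2cc(OC)cc(OC)c2Oc2cc(OC)c(Oc3cc(Br)c(C(OC)OC)c(Br)c3)c(OC)c2)c(OC)c1 | intermediate
15 | 2-(dimethoxymethyl)-1,3-dimethoxy-5-{4-[2,4-dimethoxy-6-(2,4,6-trimethoxyphenoxy)phenoxy]-2,6-dimethoxyphenoxy}benzene | COc1cc(OC)c(Oc2cc(OC)cc(OC)c2Oc2cc(OC)c(Oc3cc(OC)c(C(OC)OC)c(OC)c3)c(OC)c2)c(OC)c1 | intermediate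
16 | 4-{4-[2,4-dimethoxy-6-(2,4,6-trimethoxyphenoxy)phenoxy]-2,6-dimethoxyphenoxy}-2,6-dimethoxybenzaldehyde | COc1cc(OC)c(Oc2cc(OC)cc(OC)c2Oc2cc(OC)c(Oc3cc(OC)c(C=O)c(OC)c3)c(OC)c2)c(OC)c1 | intermediate
17 | 4-{4-[2,4-dimethoxy-6-(2,4,6-trimethoxyphenoxy)phenoxy]-2,6-dimethoxyphenoxy}-2,6-dimethoxyphenyl formate | COc1cc(OC)c(Oc2cc(OC)cc(OC)c2Oc2cc(OC)c(Oc3cc(OC)c(OC=O)c(OC)c3)c(OC)c2)c(OC)c1 | intermediate
18 | 4-{4-[2,4-dimethoxy-6-(2,4,6-trimethoxyphenoxy)phenoxy]-2,6-dimethoxyphenoxy}-2,6-dimethoxyphenol | COc1cc(OC)c(Oc2cc(OC)cc(OC)c2Oc2cc(OC)c(Oc3cc(OC)c(O)c(OC)c3)c(OC)c2)c(OC)c1 | intermediate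
19 | 2-{2-[3,5-dihydroxy-4-(3,4,5-trihydroxyphenoxy)phenoxy]-3,5-dihydroxyphenoxy}benzene-1,3,5-triol | Oc1cc(O)c(Oc2cc(O)cc(O)c2Oc2cc(O)c(Oc3cc(O)c(O)c(O)c3)c(O)c2)c(O)c1 | target

**Totals and risks**

Total step count: 11. Longest linear sequence: 11 steps (1 to 19; compounds 4, 8 and 12 are purchased).

The three steps most likely to fail are taken in order of risk.

Risk 1, step 8 (the key step): the second bromide may exchange slowly once the first methoxy group has enriched ring D, and copper-mediated replacement of bromine by hydrogen may compete, so that the exchange stops short or over-reduces. The fallback sets out from phenol 11 and brings ring D in with both methoxy groups already present. Ullmann coupling of 11 with 4-bromo-2,6-dimethoxybenzaldehyde 8 (CuI, picolinic acid, K3PO4, DMSO, 100 °C, as in step 4) should give aldehyde 16 directly, where the route is rejoined. No new compound arises on this way, hence the entry F0.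

Risk 2, step 4: the doubly ortho-substituted phenoxide of 7 may couple sluggishly, so that reduction of the bromide or base-induced degradation of the aldehyde takes over. The fallback sets out from 7 and forms the B2–O–C1 bond without copper. SNAr of 7 on 2,6-dibromo-4-fluorobenzaldehyde 12 (K2CO3, DMF, 80 °C) should give 2,6-dibromo-4-[2,4-dimethoxy-6-(2,4,6-trimethoxyphenoxy)phenoxy]benzaldehyde F1. Acetalisation of F1 (HC(OMe)3, TsOH, MeOH) should give 1,3-dibromo-2-(dimethoxymethyl)-5-[2,4-dimethoxy-6-(2,4,6-trimethoxyphenoxy)phenoxy]benzene F2. Exchange on F2 with CuBr and NaOMe in MeOH–DMF should give 2-(dimethoxymethyl)-1,3-dimethoxy-5-[2,4-dimethoxy-6-(2,4,6-trimethoxyphenoxy)phenoxy]benzene F3. Hydrolysis of F3 with 1 M HCl in THF then returns to the route at aldehyde 9.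

Risk 3, step 11: removal of the nine methyl groups may stall at partly methylated stages, and the decaphenol may be lost through air oxidation during aqueous work-up and chromatography. The fallback sets out from 18. After the BBr3 cleavage and quench, the crude phenol is not purified but acetylated at once (Ac2O, pyridine, DMAP, rt) to the stable 2-{2-[3,5-diacetoxy-4-(3,4,5-triacetoxyphenoxy)phenoxy]-3,5-diacetoxyphenoxy}benzene-1,3,5-triyl triacetate F4. F4 can be purified on silica and freed from incompletely cleaved material. Acid-catalysed methanolysis of F4 (HCl in MeOH, rt, argon) then releases 19, where the route is rejoined, without exposing phenoxides to air.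

**Further compounds**

F0 | step 8 | none | none
F1 | step 4 | 2,6-dibromo-4-[2,4-dimethoxy-6-(2,4,6-trimethoxyphenoxy)phenoxy]benzaldehyde | COc1cc(OC)c(Oc2cc(OC)cc(OC)c2Oc2cc(Br)c(C=O)c(Br)c2)c(OC)c1
F2 | step 4 | 1,3-dibromo-2-(dimethoxymethyl)-5-[2,4-dimethoxy-6-(2,4,6-trimethoxyphenoxy)phenoxy]benzene | COc1cc(OC)c(Oc2cc(OC)cc(OC)c2Oc2cc(Br)c(C(OC)OC)c(Br)c2)c(OC)c1
F3 | step 4 | 2-(dimethoxymethyl)-1,3-dimethoxy-5-[2,4-dimethoxy-6-(2,4,6-trimethoxyphenoxy)phenoxy]benzene | COc1cc(OC)c(Oc2cc(OC)cc(OC)c2Oc2cc(OC)c(C(OC)OC)c(OC)c2)c(OC)c1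
F4 | step 11 | 2-{2-[3,5-diacetoxy-4-(3,4,5-triacetoxyphenoxy)phenoxy]-3,5-diacetoxyphenoxy}benzene-1,3,5-triyl triacetate | CC(=O)Oc1cc(OC(C)=O)c(Oc2cc(OC(C)=O)cc(OC(C)=O)c2Oc2cc(OC(C)=O)c(Oc3cc(OC(C)=O)c(OC(C)=O)c(OC(C)=O)c3)c(OC(C)=O)c2)c(OC(C)=O)c1
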